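**Retrosynthetic overview**

1. Gentiside K (9) is the n-tetracosyl ester of 2,3-dihydroxybenzoic acid. It has no stereocentre, and its only ring, the benzene ring, is bought intact as 2,3-bis(benzyloxy)benzoic acid (4), so no ring is formed in the route.
2. Key disconnection: the C13–C14 bond of the alkyl chain (numbered from the ester oxygen), built as a C13=C14 alkene by Ru-catalysed cross-metathesis of tetradec-13-enyl ester 5 with dodec-1-ene (6). H2/Pd–C in the same flask then saturates the alkene and removes both O-benzyl groups, so this one operation delivers 9.
3. Enabling feature: C13 and C14 are two plain CH2 groups in an unbranched, heteroatom-free polymethylene run, twelve carbons from the ester O–CH2 and free of stereocentres. The bond can therefore be made at the alkene oxidation level, and E/Z geometry is erased on reduction. The oxygens on ring carbons C2 and C3 travel as benzyl ethers that leave under the same H2.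
4. Remaining disconnections: the ester C–O bond (Steglich, 3 + 4) and C11–C12 of alkenol 3 (Cu-catalysed allyl Grignard coupling with 11-bromoundecan-1-ol 1).

Key step: step 3

Remark: 2,3-bis(benzyloxy)benzoic acid (4) is taken as a catalogue compound; the alkene geometry of 7 is left as an E/Z mixture (E drawn in the list) because it is erased in the same operation.

Step 1
Reactants: 1 11-bromoundecan-1-ol; 2 allylmagnesium bromide
Product: 3 tetradec-13-en-1-ol
Conditions: 2 (2.5 equiv, Et2O), Li2CuCl4 (3 mol%), THF, −20 °C → rt; aq NH4Cl
Reagents that add atoms: none
Why: Kochi-type copper-catalysed sp3–sp3 Grignard cross-coupling, in which the first equivalent of 2 only converts the hydroxyl into an inert magnesium alkoxide (propene lost) and the allylcopper species from the next equivalent displaces the unhindered primary bromide, creating the C11–C12 bond of the C14 alkenol with no stereochemical issue.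

Step 2
Reactants: 3 tetradec-13-en-1-ol; 4 2,3-bis(benzyloxy)benzoic acid
Product: 5 tetradec-13-en-1-yl 2,3-bis(benzyloxy)benzoate
Conditions: DCC (1.2 equiv), DMAP (0.1 equiv), CH2Cl2, 0 °C → rt
Reagents that add atoms: none
Why: Steglich esterification, in which DCC activates acid 4 as the O-acylisourea and DMAP relays the acyl group as an N-acylpyridinium ion to the unhindered primary alcohol 3, while the benzyl ethers and the remote terminal alkene are inert to these neutral conditions.

Step 3
Reactants: 5 tetradec-13-en-1-yl 2,3-bis(benzyloxy)benzoate; 6 dodec-1-ene
Product: 9 Gentiside K (tetracosyl 2,3-dihydroxybenzoate), via tetracos-13-enyl ester 7 (not isolated), via tetracosyl dibenzyl ester 8 (not isolated)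
Conditions: 6 (5 equiv), Hoveyda–Grubbs II (3 mol%), AcOH (10 mol%), CH2Cl2, 40 °C, Ar sweep; then evaporate, 10% Pd/C, H2 (1 atm), EtOAc–EtOH, rt
Reagents that add atoms: none
Why: Olefin cross-metathesis by the Chauvin mechanism ([2+2] cycloaddition/cycloreversion through ruthenacyclobutanes) exchanges the terminal =CH2 groups of 5 and 6 for each other's alkylidene and so forges C13=C14 of the chain, loss of ethene driving the exchange forward; the closest precedent is the cross-metathesis of two unhindered terminal (type I) alkenes with one partner in excess, followed by heterogeneous hydrogenation in the same flask. No ring is closed and no stereocentre is created, and the E/Z mixture of 7 is of no consequence because Pd/C–H2 saturates the alkene to 8. The selectivity needed is cross- over homo-coupling, secured by the excess of inexpensive 6 (whose homodimer ends as docosane and is easily separated from the polar catechol ester), and positional integrity of the double bond, secured by the acetic acid additive that quenches the Ru–H species which would otherwise walk the alkene and give chain-length homologues. The alkene of 5 lies twelve methylenes away from the ester and the aryl ring, so the bis(benzyloxy)benzoate should neither chelate nor deactivate the catalyst. In the second stage Pd/C–H2 hydrogenolyses both benzylic C–O bonds of 8 to toluene and frees the 2- and 3-hydroxyls, while the primary alkyl benzoate ester, which has no benzylic C–O bond, is untouched.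

**Compound list**

1 | 11-bromoundecan-1-ol | OCCCCCCCCCCCBr | starting material
2 | allylmagnesium bromide | C=CC[Mg]Br | starting material
3 | tetradec-13-en-1-ol | C=CCCCCCCCCCCCCO | intermediate
4 | 2,3-bis(benzyloxy)benzoic acid | OC(=O)c1cccc(OCc2ccccc2)c1OCc1ccccc1 | starting material
5 | tetradec-13-en-1-yl 2,3-bis(benzyloxy)benzoate | C=CCCCCCCCCCCCCOC(=O)c1cccc(OCc2ccccc2)c1OCc1ccccc1 | intermediate
6 | dodec-1-ene | C=CCCCCCCCCCC | starting material
7 | tetracos-13-en-1-yl 2,3-bis(benzyloxy)benzoate (E/Z mixture, E drawn) | CCCCCCCCCC/C=C/CCCCCCCCCCCCOC(=O)c1cccc(OCc2ccccc2)c1OCc1ccccc1 | intermediate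
8 | tetracosyl 2,3-bis(benzyloxy)benzoate | CCCCCCCCCCCCCCCCCCCCCCCCOC(=O)c1cccc(OCc2ccccc2)c1OCc1ccccc1 | intermediate
9 | Gentiside K (tetracosyl 2,3-dihydroxybenzoate) | CCCCCCCCCCCCCCCCCCCCCCCCOC(=O)c1cccc(O)c1O | target

**Summary**

Total step count: 3. Longest linear sequence: 3 steps (1 → 3 → 5 → 9).

**Steps most likely to fail, with fallbacks**

First, step 3. The risks are migration of the double bond by ruthenium hydrides before or after the alkylidene exchange, which would give chain-length homologues that are very hard to separate, and unproductive homodimerisation of 5. The fallback sets out from 5 and comes back to the route at 7. Lemieux–Johnson cleavage of the terminal alkene of 5 (K2OsO4 cat., NaIO4, 2,6-lutidine, dioxane–H2O) should give 13-oxotridecyl 2,3-bis(benzyloxy)benzoate F1. Wittig olefination of F1 with undecylidene(triphenyl)phosphorane F2 (generated from undecyltriphenylphosphonium bromide and NaHMDS, THF, −78 °C → rt) forms the same C13=C14 bond at a fixed position and should give 7 as a Z-rich mixture. This is then hydrogenated over Pd/C as in the second stage of step 3, passing through 8 to 9.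

Second, step 1. The risk is precipitation of the bromomagnesium alkoxide, which stalls the copper-catalysed displacement, together with competing halogen–metal exchange and reduction of the bromide. The fallback sets out from 1 and comes back at 3, and it masks the protic group so that the coupling runs on a homogeneous, aprotic substrate. Protection with 3,4-dihydro-2H-pyran (PPTS, CH2Cl2) should give 2-[(11-bromoundecyl)oxy]oxane F3. Coupling with 2 (1.3 equiv, Li2CuCl4 cat., THF) should give 2-(tetradec-13-en-1-yloxy)oxane F4, and acetal exchange (PPTS, MeOH, 50 °C) should release 3.

Third, step 2. The risk is rearrangement of the O-acylisourea of the ortho-substituted, hindered acid to the unreactive N-acylurea faster than acyl transfer. The fallback sets out from 3 and comes back at 5, and it reverses the polarity of the ester bond formation (carboxylate as nucleophile, alcohol carbon as electrophile). Mesylation of 3 (MsCl, Et3N, CH2Cl2, 0 °C) should give tetradec-13-en-1-yl methanesulfonate F5, and O-alkylation of acid 4 with F5 (Cs2CO3, DMF, 60 °C) should give 5.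

**Further compounds**

F1 | step 3 | 13-oxotridecyl 2,3-bis(benzyloxy)benzoate | O=CCCCCCCCCCCCCOC(=O)c1cccc(OCc2ccccc2)c1OCc1ccccc1
F2 | step 3 | undecylidene(triphenyl)phosphorane | CCCCCCCCCCC=P(c1ccccc1)(c1ccccc1)c1ccccc1
F3 | step 1 | 2-[(11-bromoundecyl)oxy]oxane (racemic) | BrCCCCCCCCCCCOC1CCCCO1
F4 | step 1 | 2-(tetradec-13-en-1-yloxy)oxane (racemic) | C=CCCCCCCCCCCCCOC1CCCCO1
F5 | step 2 | tetradec-13-en-1-yl methanesulfonate | C=CCCCCCCCCCCCCOS(C)(=O)=O
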